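If G in these flasks grows as E meets Z, the thing to watch is how much of each stands together in the last minutes of the run, and the earlier runs let that be counted.

the same everywhere: Q 35 mM (held)

| charge | E | L | remark | time |
|---|---|---|---|---|
| zeta | 0.10 M | 2 equiv | run made earlier |  |
| theta | 0.10 M | 1 equiv | run made earlier |  |
| eta | 0.10 M | 1.5 equiv | run made earlier |  |
| gamma | 0.20 M | 2 equiv | run made earlier |  |
| larch | 0.10 M | 2.00 equiv | everything together at the start | 5.0 min |
| ash | 0.10 M (fed, over 3.0 min) | 2.00 equiv | all else is in the flask from the start; the feed brings no volume worth counting | 5.0 min |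
| alder | 0.10 M | 2.00 equiv (fed, over 3.0 min) | all else is in the flask from the start; the feed brings no volume worth counting | 5.0 min |

| run | time / min | G / % | Z / % | E / % |
|---|---|---|---|---|
| zeta | 0.200 | 0.2 | 0 | 98.4 |
| zeta | 0.667 | 1.3 | 1.0 | 95.1 |
| zeta | 1.00 | 0 | 0 | 91.4 |
| zeta | 1.50 | 2.1 | 1.7 | 86.7 |
| zeta | 2.50 | 4.5 | 5.3 | 79.3 |
| zeta | 3.00 | 8.0 | 9.1 | 75.4 |
| theta | 0.833 | 0 | 2.3 | 95.5 |
| theta | 1.50 | 0.2 | 0.1 | 95.4 |
| theta | 2.50 | 3.4 | 4.3 | 89.9 |
| theta | 3.00 | 3.9 | 4.9 | 86.9 |
| theta | 4.00 | 9.3 | 5.3 | 81.7 |
| theta | 5.00 | 15.0 | 7.8 | 78.2 |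
| eta | 0.833 | 0.2 | 1.2 | 93.8 |
| eta | 1.50 | 0.9 | 3.6 | 91.5 |
| eta | 2.50 | 3.4 | 4.1 | 83.1 |
| eta | 3.00 | 6.6 | 6.5 | 81.4 |
| eta | 4.00 | 14.5 | 10.3 | 72.9 |
| eta | 5.00 | 22.6 | 9.4 | 67.1 |
| gamma | 0.417 | 0 | 0 | 91.2 |
| gamma | 0.833 | 0.5 | 0 | 87.9 |
| gamma | 1.33 | 0.9 | 3.0 | 78.3 |
| gamma | 2.50 | 10.1 | 5.4 | 62.1 |
| gamma | 5.00 | 31.6 | 9.6 | 36.8 |

(scatter of a reading: 1 percentage point)

- percent here means E units held: one G counts as two
- at the start none of J is dissolved
- what may be going on: E + L -> D; L + J -> X; D + X -> Z; E + Z -> G; Q <-> J

* the flask with the highest amount of G, in percent of the E charged ("all alike" if they lie within 1.5 percentage points) (larch / ash / alder / all alike)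
* final G, as a percentage of the E charged, in larch
* final G, as a percentage of the E charged, in ash
* final G, as a percentage of the E charged, in alder

Let e and z be the fractions of the E charge standing as E and Z; one G counts as two, so G should climb by two units per pairing, at two times κ·e·z per minute. The means over the last gamma interval, scaled to the charge of 0.10 M, give the pairing constant κ (Z goes pseudo-first-order at κ·e), as a reading, 0.580 /min.

The zeta run has the recipe of larch, so both chemists hold its last e and z up to 5.0 min and get 23.9% for larch. The first chemist argues that a steady feed of E holds about half of e on average, so that by the end of its feed ash should have lost half of what zeta had lost at its last reading and made half of its G. On this view ash stands at e = 87.7%, higher than zeta, and with zeta's z it comes to 22.5%; the gap to larch is 1.4 percentage points, inside the margin, so this chemist counts larch and ash as alike.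

The second chemist, whom I join, puts that answer back in: Z was made from the same halved E, so z starts at half of zeta's. Held there, ash gives 13.3%; but z climbs again, so my own midpoint is 17.9%, below larch, with alder treated the same way. The forecast takes this side with a higher ash: larch, with 26%, 21% and 18% for larch, ash and alder, saying “Feeding E keeps E low while Z starts”.

The flask gives larch as the highest, with 25.8% in larch, 17.5% in ash and 16.8% in alder.

    E + L → D (k = 0.00770 /M/s)
    L + J → X (k = 0.210 /M/s)
    D + X → Z (k = 0.940 /M/s)
    E + Z → G (k = 0.0990 /M/s)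
    Q ⇌ J, rate k5*(csat - [J]) (kL = 0.00600 /s)

From the end of its feed, ash reckoned with κ on the mean of its e·z at 3.00 min and at 5.00 min comes to 16.1%, against the 17.5% of the flask. The first chemist's alikeness does hold between the two fed flasks, ash and alder, 0.70 points apart, inside the margin. A neighbour of larch with 3.40 equiv of L ends with z at 21.1% and e at 38.3%, so κ gives G a closing rate of 0.0937 /min, against 0.0844 /min for larch itself at its end, and G in that neighbour stands at 32.4%.

The data are simulated from invented constants.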